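**Retrosynthetic overview**
- Target ⇐ C1 ketone with O4 and O6 as trimethylsilyl ethers and the 8-acetate already in place (Luche reduction, desilylation).
- Ring B is closed last through C7–C8: a SmI2 ketyl (the C8 aldehyde carbon as nucleophile) adds 6-exo to the enoate β-carbon C7, loss of β-acetate reveals the methylene ester, and O8–Sm is trapped as the acetate.
- C6–C7 before that: indium Barbier addition of a 3-bromo-2-(bromomethyl)acrylate (acrylate β-carbon as nucleophile) to the C6 aldehyde, then an SN2′ acetate shift.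
- C5 and quaternary C10: cuprate 1,4-addition and enolate allylation on (R)-4-silyloxy-2,4-dimethylcyclohexenone; the two alkenes are later cleaved one after the other to the C6 and C8 aldehydes.
- Ring A is formed first by ring-closing metathesis of a dienone from (R)-linalool, which supplies C4 with its OH and methyl; ring order A, then B.

Assumption: commercial (R)-(−)-linalool is used at its natural enantiomeric purity (upgraded by recrystallising a later intermediate if needed); eudesmane numbering (C1–C15) is used for the carbons of all intermediates.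

**Step 1**
Reactants: 1 (R)-(−)-linalool
Product: 3 (6R)-6-hydroxy-2,6-dimethylocta-1,7-dien-3-one, via secondary allylic hydroperoxide 2 (not isolated)
Conditions: O2, hν (visible), tetraphenylporphyrin (cat.), CH2Cl2, 0 °C; then Ac2O, pyridine, 0 °C → rt
Reagents that add atoms: dioxygen O=O
Why: Schenck ene reaction of singlet oxygen at the trisubstituted alkene gives (with its separable tertiary regioisomer, roughly 1:1) the secondary allylic hydroperoxide, which Ac2O/pyridine dehydrates by Kornblum–DeLaMare elimination to the isopropenyl ketone, the vinyl group and the carbinol stereocenter (future C4, R) being untouched.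

**Step 2**
Reactants: 3 (6R)-6-hydroxy-2,6-dimethylocta-1,7-dien-3-one
Product: 4 (4R)-4-hydroxy-2,4-dimethylcyclohex-2-en-1-one
Conditions: second-generation Hoveyda–Grubbs catalyst RuCl2(H2IMes)(=CH-C6H4-2-OiPr) (5 mol %), toluene, 80 °C
Reagents that add atoms: none
Why: Ring-closing metathesis: the catalyst loads on the vinyl carbinol and closes ring A onto the 1,1-disubstituted enone alkene with loss of ethylene, giving the trisubstituted cyclohexenone without touching C4.

**Step 3**
Reactants: 4 (4R)-4-hydroxy-2,4-dimethylcyclohex-2-en-1-one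
Product: 5 (4R)-2,4-dimethyl-4-(trimethylsilyloxy)cyclohex-2-en-1-one
Conditions: 1-(trimethylsilyl)imidazole, CH2Cl2, rt
Reagents that add atoms: 1-(trimethylsilyl)imidazole C[Si](C)(C)n1ccnc1
Why: Silyl transfer from the neutral N-silylimidazole caps the tertiary alcohol without enolising the enone, so that the next addition is steered anti to the C4 oxygen instead of being delivered by it.

**Step 4**
Reactants: 5 (4R)-2,4-dimethyl-4-(trimethylsilyloxy)cyclohex-2-en-1-one
Product: 8 (2R,3R,4R)-4-hydroxy-2,4-dimethyl-3-(2-methylprop-1-en-1-yl)-2-(prop-2-en-1-yl)cyclohexan-1-one, via bromomagnesium enolate 6 (not isolated), via trimethylsilyl ether 7 (not isolated)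
Conditions: (2-methylprop-1-enyl)MgBr, CuBr·SMe2 (20 mol %), THF, −78 → −30 °C; then allyl bromide, HMPA, −30 °C → rt; then 1 M HCl, THF, 0 °C
Reagents that add atoms: (2-methylprop-1-en-1-yl)magnesium bromide CC(C)=C[Mg]Br; allyl bromide C=CCBr
Why: Copper-catalysed Grignard 1,4-addition occurs anti to the pseudoaxial γ-silyloxy group (C6 unit cis to the C4 methyl, sets C5), the regiodefined magnesium enolate is C-allylated anti to the new pseudoaxial C5 substituent (sets the quaternary C10, allyl trans to C5–C6), and the acid work-up hydrolyses the silyl ether to free the 4-OH for the chelation-controlled step 7.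

**Step 5**
Reactants: 8 (2R,3R,4R)-4-hydroxy-2,4-dimethyl-3-(2-methylprop-1-en-1-yl)-2-(prop-2-en-1-yl)cyclohexan-1-one
Product: 9 (1R,2R,6R)-6-hydroxy-2,6-dimethyl-3-oxo-2-(prop-2-en-1-yl)cyclohexane-1-carbaldehyde
Conditions: O3 (1.0 equiv), CH2Cl2, pyridine, −78 °C; then Me2S
Reagents that add atoms: ozone [O-][O+]=O
Why: Selective ozonolysis: the electron-rich trisubstituted alkene reacts far faster than the monosubstituted allyl group, so one equivalent of ozone unmasks only the C6 aldehyde and leaves the allyl group as the latent C8 aldehyde.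

**Step 6**
Reactants: 10 methyl 2-(bromomethyl)prop-2-enoate
Product: 12 methyl (Z)-3-bromo-2-(bromomethyl)prop-2-enoate, via tribromo ester 11 (not isolated)
Conditions: Br2, CH2Cl2, 0 °C → rt; then Et3N, 0 °C
Reagents that add atoms: bromine BrBr
Why: Bromine addition to the acrylate gives the symmetrical tribromide, whose only possible E2 dehydrobromination (H from a CH2Br, Br from the α-carbon) restores conjugation and gives the β-bromoacrylate, mainly the Z isomer (either geometry serves in step 7).

**Step 7**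
Reactants: 9 (1R,2R,6R)-6-hydroxy-2,6-dimethyl-3-oxo-2-(prop-2-en-1-yl)cyclohexane-1-carbaldehyde; 12 methyl (Z)-3-bromo-2-(bromomethyl)prop-2-enoate
Product: 13 methyl (4R)-3-bromo-4-hydroxy-4-[(1S,2R,6R)-6-hydroxy-2,6-dimethyl-3-oxo-2-(prop-2-en-1-yl)cyclohexyl]-2-methylidenebutanoate (C7 epimers)
Conditions: In powder, THF/H2O (1:1), rt
Reagents that add atoms: none
Why: Proposed new method: indium inserts into the allylic C–Br bond of 12 (the vinyl C–Br is inert) and the resulting γ-bromo-2-(methoxycarbonyl)allylindium adds through its CHBr terminus (SE2′) to the aldehyde only, so the acrylate β-carbon C7, normally an electrophile, acts as the nucleophile; the free 4-OH and the aldehyde oxygen bind trivalent indium in a trans-fused six-membered chelate whose β face is screened by the two axial methyls, so C7 enters from the α face and sets the 6α-carbinol, while the C7 configuration is irrelevant because it is erased in step 8; the closest known reactions are Barbier allylations of aldehydes in water with 2-(bromomethyl)acrylates and with 1,3-dibromopropene (which gives bromohydrins) and the chelation-controlled indium allylation of β-hydroxy aldehydes.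

**Step 8**
Reactants: 13 methyl (4R)-3-bromo-4-hydroxy-4-[(1S,2R,6R)-6-hydroxy-2,6-dimethyl-3-oxo-2-(prop-2-en-1-yl)cyclohexyl]-2-methylidenebutanoate
Product: 15 methyl (2E,4S)-2-(acetoxymethyl)-4-[(1S,2R,6R)-2,6-dimethyl-3-oxo-2-(prop-2-en-1-yl)-6-(trimethylsilyloxy)cyclohexyl]-4-(trimethylsilyloxy)but-2-enoate, via diol acetate 14 (not isolated)
Conditions: KOAc, 18-crown-6 (cat.), MeCN, rt; then 1-(trimethylsilyl)imidazole, rt
Reagents that add atoms: potassium acetate CC(=O)[O-].[K+]; 1-(trimethylsilyl)imidazole C[Si](C)(C)n1ccnc1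
Why: SN2′ displacement of the doubly activated secondary allylic bromide by acetate (as with Morita–Baylis–Hillman bromides) moves the alkene to C7=C11 and gives the thermodynamically preferred E enoate with C6 trans to the ester (no butenolide can form), after which both hydroxyls are silylated so that the coming aldehyde cannot form a lactol and O8 will be the only free oxygen after ring closure.

**Step 9**
Reactants: 15 methyl (2E,4S)-2-(acetoxymethyl)-4-[(1S,2R,6R)-2,6-dimethyl-3-oxo-2-(prop-2-en-1-yl)-6-(trimethylsilyloxy)cyclohexyl]-4-(trimethylsilyloxy)but-2-enoate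
Product: 16 methyl (2E,4S)-2-(acetoxymethyl)-4-[(1S,2R,6R)-2,6-dimethyl-3-oxo-2-(2-oxoethyl)-6-(trimethylsilyloxy)cyclohexyl]-4-(trimethylsilyloxy)but-2-enoate
Conditions: O3 (1.0 equiv), CH2Cl2, pyridine, −78 °C; then Me2S
Reagents that add atoms: ozone [O-][O+]=O
Why: Ozonolysis of the monosubstituted alkene, which is much more electron-rich than the ester-conjugated trisubstituted alkene, releases the C8 aldehyde.

**Step 10 (key step)**
Reactants: 16 methyl (2E,4S)-2-(acetoxymethyl)-4-[(1S,2R,6R)-2,6-dimethyl-3-oxo-2-(2-oxoethyl)-6-(trimethylsilyloxy)cyclohexyl]-4-(trimethylsilyloxy)but-2-enoate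
Product: 18 methyl 8α-acetoxy-1-oxo-4α,6α-bis(trimethylsilyloxy)-5αH,7αH-eudesm-11(13)-en-12-oate, via samarium alkoxide 17 (not isolated)
Conditions: SmI2 (2.3 equiv), HMPA, THF, −78 °C, 0.01 M; then Ac2O, DMAP, −78 → 0 °C
Reagents that add atoms: acetic anhydride CC(=O)OC(C)=O
Why: Proposed new method: SmI2 reduces the aldehyde (much faster than the hindered ketone or the enoate) to a ketyl, a carbonyl carbon of reversed polarity, which attacks the electrophilic enoate β-carbon C7 in a 6-exo chair transition state with O–Sm, the C6 silyloxy group and the enoate all equatorial and O–Sm anti to the enoate (the usual trans outcome of ketyl–olefin closures, whereas allyl-metal closures tend to cis), setting the 7β side chain and 8α oxygen and closing ring B as a trans-decalin; a second electron gives the samarium ester enolate, which expels the β-acetate (E1cB) to unveil the 11(13)-methylene ester, and Ac2O traps the only alkoxide present as the 8α-acetate before it can lactonise onto the ester; the closest known reactions are SmI2 ketyl–olefin 6-exo cyclisations onto enoates and β-eliminations of samarium ester enolates.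

**Step 11**
Reactants: 18 methyl 8α-acetoxy-1-oxo-4α,6α-bis(trimethylsilyloxy)-5αH,7αH-eudesm-11(13)-en-12-oate
Product: 20 methyl 8α-acetoxy-1β,4α,6α-trihydroxy-5αH,7αH-eudesm-11(13)-en-12-oate (CNP0272656.1), via silylated 1β-alcohol 19 (not isolated)
Conditions: NaBH4, CeCl3·7H2O, MeOH, −78 → −20 °C; then aq. citric acid, MeOH, rt
Reagents that add atoms: none
Why: Luche reduction delivers hydride axially from the α face of the trans-decalin C1 ketone, anti to the axial C10 methyl, giving the equatorial 1β-alcohol without touching the acrylate or the acetate, and dilute citric acid then removes both trimethylsilyl ethers under conditions too mild for lactonisation.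

**Compound list**
1 | (R)-(−)-linalool, (3R)-3,7-dimethylocta-1,6-dien-3-ol | C=C[C@](C)(O)CCC=C(C)C | starting material
2 | (6R)-3-hydroperoxy-2,6-dimethylocta-1,7-dien-6-ol (C3 epimers) | C=C[C@](C)(O)CCC(OO)C(C)=C | intermediate
3 | (6R)-6-hydroxy-2,6-dimethylocta-1,7-dien-3-one | C=C[C@](C)(O)CCC(=O)C(C)=C | intermediate
4 | (4R)-4-hydroxy-2,4-dimethylcyclohex-2-en-1-one | CC1=C[C@](C)(O)CCC1=O | intermediate
5 | (4R)-2,4-dimethyl-4-(trimethylsilyloxy)cyclohex-2-en-1-one | CC1=C[C@](C)(O[Si](C)(C)C)CCC1=O | intermediate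
6 | bromomagnesium (3R,4R)-2,4-dimethyl-3-(2-methylprop-1-en-1-yl)-4-(trimethylsilyloxy)cyclohex-1-en-1-olate | CC(C)=C[C@@H]1C(C)=C(O[Mg]Br)CC[C@@]1(C)O[Si](C)(C)C | intermediate
7 | (2R,3R,4R)-2,4-dimethyl-3-(2-methylprop-1-en-1-yl)-2-(prop-2-en-1-yl)-4-(trimethylsilyloxy)cyclohexan-1-one | CC(C)=C[C@@H]1[C@@](C)(CC=C)C(=O)CC[C@@]1(C)O[Si](C)(C)C | intermediate
8 | (2R,3R,4R)-4-hydroxy-2,4-dimethyl-3-(2-methylprop-1-en-1-yl)-2-(prop-2-en-1-yl)cyclohexan-1-one | CC(C)=C[C@@H]1[C@@](C)(CC=C)C(=O)CC[C@@]1(C)O | intermediate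
9 | (1R,2R,6R)-6-hydroxy-2,6-dimethyl-3-oxo-2-(prop-2-en-1-yl)cyclohexane-1-carbaldehyde | O=C[C@@H]1[C@@](C)(CC=C)C(=O)CC[C@@]1(C)O | intermediate
10 | methyl 2-(bromomethyl)prop-2-enoate | C=C(CBr)C(=O)OC | starting material
11 | methyl 2,3-dibromo-2-(bromomethyl)propanoate | BrCC(Br)(CBr)C(=O)OC | intermediate
12 | methyl (Z)-3-bromo-2-(bromomethyl)prop-2-enoate | Br/C=C(\CBr)C(=O)OC | intermediate
13 | methyl (4R)-3-bromo-4-hydroxy-4-[(1S,2R,6R)-6-hydroxy-2,6-dimethyl-3-oxo-2-(prop-2-en-1-yl)cyclohexyl]-2-methylidenebutanoate (epimers at the CHBr carbon, C7) | C=C(C(=O)OC)C(Br)[C@H](O)[C@@H]1[C@@](C)(CC=C)C(=O)CC[C@@]1(C)O | intermediate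
14 | methyl (2E,4S)-2-(acetoxymethyl)-4-hydroxy-4-[(1S,2R,6R)-6-hydroxy-2,6-dimethyl-3-oxo-2-(prop-2-en-1-yl)cyclohexyl]but-2-enoate | COC(=O)/C(COC(C)=O)=C/[C@H](O)[C@@H]1[C@@](C)(CC=C)C(=O)CC[C@@]1(C)O | intermediate
15 | methyl (2E,4S)-2-(acetoxymethyl)-4-[(1S,2R,6R)-2,6-dimethyl-3-oxo-2-(prop-2-en-1-yl)-6-(trimethylsilyloxy)cyclohexyl]-4-(trimethylsilyloxy)but-2-enoate | COC(=O)/C(COC(C)=O)=C/[C@H](O[Si](C)(C)C)[C@@H]1[C@@](C)(CC=C)C(=O)CC[C@@]1(C)O[Si](C)(C)C | intermediate
16 | methyl (2E,4S)-2-(acetoxymethyl)-4-[(1S,2R,6R)-2,6-dimethyl-3-oxo-2-(2-oxoethyl)-6-(trimethylsilyloxy)cyclohexyl]-4-(trimethylsilyloxy)but-2-enoate | COC(=O)/C(COC(C)=O)=C/[C@H](O[Si](C)(C)C)[C@@H]1[C@@](C)(CC=O)C(=O)CC[C@@]1(C)O[Si](C)(C)C | intermediate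
17 | diiodosamarium 8α-alkoxide of methyl 8α-hydroxy-1-oxo-4α,6α-bis(trimethylsilyloxy)-5αH,7αH-eudesm-11(13)-en-12-oate | C=C(C(=O)OC)[C@H]1[C@H](O[Si](C)(C)C)[C@@H]2[C@@](C)(C[C@@H]1O[Sm](I)I)C(=O)CC[C@@]2(C)O[Si](C)(C)C | intermediate
18 | methyl 8α-acetoxy-1-oxo-4α,6α-bis(trimethylsilyloxy)-5αH,7αH-eudesm-11(13)-en-12-oate (10β-methyl, trans-decalin) | C=C(C(=O)OC)[C@H]1[C@H](O[Si](C)(C)C)[C@@H]2[C@@](C)(C[C@@H]1OC(C)=O)C(=O)CC[C@@]2(C)O[Si](C)(C)C | intermediate
19 | methyl 8α-acetoxy-1β-hydroxy-4α,6α-bis(trimethylsilyloxy)-5αH,7αH-eudesm-11(13)-en-12-oate | C=C(C(=O)OC)[C@H]1[C@H](O[Si](C)(C)C)[C@@H]2[C@@](C)(C[C@@H]1OC(C)=O)[C@H](O)CC[C@@]2(C)O[Si](C)(C)C | intermediate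
20 | methyl 2-[(1S,2S,3S,4aR,5R,8R,8aS)-3-(acetyloxy)-1,5,8-trihydroxy-4a,8-dimethyldecahydronaphthalen-2-yl]prop-2-enoate (methyl 8α-acetoxy-1β,4α,6α-trihydroxy-5αH,7αH-eudesm-11(13)-en-12-oate) | C=C(C(=O)OC)[C@H]1[C@H](O)[C@@H]2[C@@](C)(C[C@@H]1OC(C)=O)[C@H](O)CC[C@@]2(C)O | target

**Step count**
Total steps: 11 (ten on the main line from 1, one for reagent 12). Longest linear sequence: 10 steps (1 → 20, steps 1–5 and 7–11).

**Three steps most likely to fail**

Step 10 (key ring closure). SmI2 may reduce the allylic acetate or enoate before the ketyl forms, and the trans 7,8-relationship rests on the ketyl–olefin transition-state model. Fallback, setting out from 16 and coming back to the route at 18: make C7 the carbon of reversed polarity instead of C8. Pd(PPh3)4 (5 mol %) with InI in THF/HMPA ionises the allylic acetate at zerovalent palladium and transmetalates the π-allyl unit to an allylindium, which adds through C7 to the C8 aldehyde in a closed six-membered transition state to give the alcohol methyl 8α-hydroxy-1-oxo-4α,6α-bis(trimethylsilyloxy)-5αH,7αH-eudesm-11(13)-en-12-oate F6. Ac2O, pyridine and DMAP then give 18. Here reduction of the allyl acetate, the main failure mode of step 10, is the productive path; the 7,8-configuration would have to be checked, since allyl-metal closures lean towards the cis arrangement.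

Step 7 (indium γ-bromoallylation). The hindered aldehyde may react slowly, the allylindium may attack through its CH2 terminus, or the chelate control at C6 may be weak. Fallback, setting out from 12 and 9 and coming back at 14: KOAc in DMF displaces only the allylic bromide of 12 to give the vinyl bromide methyl (E)-2-(acetoxymethyl)-3-bromoprop-2-enoate F5. A Nozaki–Hiyama–Kishi coupling of F5 with 9 (CrCl2, NiCl2 cat., DMF, rt) then joins the acrylate β-carbon as a vinylchromium nucleophile to the aldehyde with retention of alkene geometry. This gives 14 directly, without the bromohydrin and the SN2′ step, and 14 is silylated as in step 8. Facial selectivity at C6 is then not chelate-controlled and the epimer ratio must be checked.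

Step 4 (1,4-addition to a hindered enone and allylation to the quaternary C10). The 2-methylpropenyl cuprate may add poorly next to the quaternary C4. Fallback, setting out from 5 and coming back at 9: the much smaller vinyl group is added instead (vinylMgBr, CuBr·SMe2 cat., THF), which gives bromomagnesium (3R,4R)-3-ethenyl-2,4-dimethyl-4-(trimethylsilyloxy)cyclohex-1-en-1-olate F1. Allyl bromide/HMPA gives (2R,3R,4R)-3-ethenyl-2,4-dimethyl-2-(prop-2-en-1-yl)-4-(trimethylsilyloxy)cyclohexan-1-one F2, and the acid work-up gives (2R,3R,4R)-3-ethenyl-4-hydroxy-2,4-dimethyl-2-(prop-2-en-1-yl)cyclohexan-1-one F3. Because ozone cannot tell vinyl from allyl, the C6 aldehyde is released by hydroxyl-directed epoxidation (VO(acac)2 cat., t-BuOOH; the 4-OH is homoallylic to the vinyl group only), which gives (2R,3S,4R)-4-hydroxy-2,4-dimethyl-3-(oxiran-2-yl)-2-(prop-2-en-1-yl)cyclohexan-1-one F4. H5IO6 cleavage of F4 gives 9.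

**Further compounds**
F1 | step 4 | bromomagnesium (3R,4R)-3-ethenyl-2,4-dimethyl-4-(trimethylsilyloxy)cyclohex-1-en-1-olate | C=C[C@@H]1C(C)=C(O[Mg]Br)CC[C@@]1(C)O[Si](C)(C)C
F2 | step 4 | (2R,3R,4R)-3-ethenyl-2,4-dimethyl-2-(prop-2-en-1-yl)-4-(trimethylsilyloxy)cyclohexan-1-one | C=C[C@@H]1[C@@](C)(CC=C)C(=O)CC[C@@]1(C)O[Si](C)(C)C
F3 | step 4 | (2R,3R,4R)-3-ethenyl-4-hydroxy-2,4-dimethyl-2-(prop-2-en-1-yl)cyclohexan-1-one | C=C[C@@H]1[C@@](C)(CC=C)C(=O)CC[C@@]1(C)O
F4 | step 4 | (2R,3S,4R)-4-hydroxy-2,4-dimethyl-3-(oxiran-2-yl)-2-(prop-2-en-1-yl)cyclohexan-1-one (oxirane epimers) | C1OC1[C@@H]2[C@@](C)(CC=C)C(=O)CC[C@@]2(C)O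
F5 | step 7 | methyl (E)-2-(acetoxymethyl)-3-bromoprop-2-enoate | Br/C=C(\COC(C)=O)C(=O)OC
F6 | step 10 | methyl 8α-hydroxy-1-oxo-4α,6α-bis(trimethylsilyloxy)-5αH,7αH-eudesm-11(13)-en-12-oate | C=C(C(=O)OC)[C@H]1[C@H](O[Si](C)(C)C)[C@@H]2[C@@](C)(C[C@@H]1O)C(=O)CC[C@@]2(C)O[Si](C)(C)C
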